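The activator charged in the flask stands to that of the maple run as 2.00 to 1, at the same 1.0 M of starting material, and I want to know what that ratio does to the clock.

| flask | starting material | activator | remark | time |
|---|---|---|---|---|
| maple | 1 M | 1 M | run made earlier |  |
| flask | 1.0 M | 2.00 M |  | 2.0 min |

- maple (time / s: ring / %, starting material / %): 10.0: 13, 70; 12.0: 17, 67; 20.0: 23, 51; 25.0: 29, 45; 30.0: 31, 38; 40.0: 37, 32

(readings scatter by 1.5 percentage points)

* amount of ring in percent of the starting material charged, at 6.0 s, 30 s and 2.0 min

- a species is counted by the starting material in it: one open dimer or homo dimer counts as two
- what may be going on: starting material + activator -> activated form; starting material + activated form -> open dimer; 2 starting material -> homo dimer; activated form -> ring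

1. In the maple run the starting material reads 51 %, close to half, at 20.0 s. I take that as its first half-life, scatter included.

2. My bench rule treats the loss as pseudo-first-order in starting material, with a rate constant proportional to [activator]. The half-life of the flask, the maple half-life scaled by the ratio of charges, is then 10.0 s.

3. The maple run also gives ring per starting material lost: 54.4 % at 40.0 s. Held constant, this gives me 18.5 % of ring at 6.0 s and 47.6 % at 30 s in the flask.

4. The rule has a border: in the flask, activator stands to starting material as 2.00 to 1, so I can't treat [activator] as constant. Starting material is the limiting reagent, and if each one takes one activator, the flask keeps at least 0.500 of its [activator]. The late half-life may therefore stretch to 20.0 s. So by my count 2.0 min holds between 6.00 and 12.0 half-lives; the first of these counts leaves 1.56 % of starting material, and I commit to about 54.4 % of ring.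

5. The forecast gives 16 %, 50 % and 63 %. Its clock, “starting material is consumed at roughly 0.07 /s”, matches my 0.0693 s⁻¹, but its last value is higher than mine.

6. The flask gives 17.6 %, 50.5 % and 66.6 % of ring, so the forecast stands within its margin.

    starting material + activator → activated form (k = 0.0290 L mol⁻¹ s⁻¹)
    starting material + activated form → open dimer (k = 0.531 L mol⁻¹ s⁻¹)
    2 starting material → homo dimer (k = 0.00488 L mol⁻¹ s⁻¹)
    activated form → ring (k = 1.19 s⁻¹)

At 0.200 min the flask holds 43.8 % of starting material, against 43.5 % counted with 10.0 s. Activated form has two exits, and their ratio, k4 over k2[starting material], a selectivity factor, is 2.24 at the charge. In the flask at 0.187 min, 1.12 half-lives in, it is 4.9, twice that, and by 0.400 min, 2.40 half-lives in, the open dimer step has 92 % of its turnover behind it.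

All runs come from a simulation for substances that don't exist.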